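## Structural features

Guanipiperazine A (20) contains a guanine, a phenol ring (ring A), a para-phenylene ring (ring B) and a piperazine. Ring A is bonded to guanine C8 by a biaryl C-C bond and to ring B through a diaryl ether oxygen, and each benzene ring is tied by one CH2 group to the piperazine (ring B to C2, ring A to C5). Ring A (bridged meta), ring B (bridged para), the ether oxygen, the two CH2 groups and one C-C-N-C edge of the piperazine form a 14-membered cyclophane. On ring A the OH lies between the guanine-bearing carbon and the aryloxy carbon, and the benzylic CH2 is para to the OH and meta to the ether oxygen. The only stereocentres are piperazine C2 and C5, which are 1,4-related and not adjacent; both are S and hence cis, as expected from the α-carbons of two L-amino acids once a diketopiperazine is reduced. Fragile groups are the oxidisable phenol, the two secondary amines (which condense with aldehydes), and the poorly soluble, amphoteric guanine, which is best added late. The real difficulty is closing the rigid, strained 14-membered meta,para-cyclophane, and after that placing guanine at the hindered position ortho to the phenol. The key step uses the fact that the ring A benzylic CH2 and piperazine C5 are Cβ and Cα of an alanine. The aryl-CH2 bond para to the phenol oxygen can therefore be made from an alanine methyl C-H and a ring A iodide, while the future piperazine atoms N1 and C3 are still the amide nitrogen and the carboxylate of a dipeptide and can hold the metal.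

## Logic of the disconnections

20 to 19: the two N-CO(carbamate) bonds are cut. The secondary amines cannot coexist with the aldehyde used two steps earlier, and the carbamates keep the late intermediates soluble and chromatographable. The forward step is an acidolysis that must leave guanine, phenol and diaryl ether alone.

19 to 15 and 16: the C8-N7 and C8-N9 bonds of the imidazole are cut. Guanine is the least tractable part, so it is built last on a ring A aldehyde carbon from commercial 16. The target thereby shrinks to a purine-free cyclophane. The forward step must condense at the 5-amino group and dehydrogenate the aminal without oxidising the phenol.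

15 to 14: the ring A C-CHO bond is cut. The position is the only free one ortho to the phenol, because para carries the CH2 and the other ortho position the aryloxy group. The forward step must be strictly ortho-selective and must not harm the carbamates.

14 to 13: the two N-CO bonds are cut, as a functional-group operation. The forward step must acylate nitrogen and not the phenol.

13 to 12: the O-CH3 bond of ring A is restored. A methyl ether is the phenol mask that survives palladium, silver, hydrazine and borane. The forward demethylation must spare the diaryl ether.

12 to 11: the two ring CH2 groups next to nitrogen are returned to lactam carbonyls. The piperazine thus becomes a cyclodipeptide whose stereocentres are amino-acid α-carbons. The forward reduction must not epimerise them.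

11 to 9: the lactam N-C(=O) bond between the alanine-derived nitrogen and the tyrosine carbonyl is cut. What remains is a macrocyclic dipeptide with a free amine and a free acid. The forward closure needs the amide inside the 14-membered ring to turn cis and must avoid an activated C-terminal acyl species that could epimerise.

9 to 8: the N-phthaloyl group is restored. It is the nitrogen mask that the C-H activation needs (no N-H, no oxazolone). The forward hydrazinolysis must leave the amide and the acid untouched.

8 to 7: the ring A C(aryl)-CH2 bond, para to the methoxy group, is cut to an aryl iodide and an alanine methyl group. The macrocycle opens to a linear dipeptide in which both stereocentres are bought and none must be set. The forward step must activate the β-C-H selectively, prefer intramolecular coupling, and tolerate the free acid that directs it.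

7 to 6: the acid is masked as a tert-butyl ester. Acidolysis frees it without hydroxide (which would open the phthalimide) and without an organotin reagent. The forward step must trap the tert-butyl cation.

6 to 4 and 5: the diaryl ether C-O bond between ring B and the ring A oxygen is cut. A room-temperature copper-mediated boronic acid-phenol coupling leaves the C-I bond and the α-centres alone. The forward step needs O-arylation of a guaiacol-type OH to outrun decay of the boronic acid.

4 to 2 and 3: the peptide bond is cut. Coupling before etherification removes any need for a temporary carbamate on the tyrosine nitrogen. The forward step must not racemise 3.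

2 to 1: the ester O-C(CH3)3 bond is cut, leaving a commercial amino acid. The forward step must esterify in the presence of a free amine and a boronic acid.

## Other disconnections considered

Alternative 1: The cut is at C8-N7 and C8-N9 of guanine, leading to the N,N'-di-Boc macrocyclic salicylaldehyde A2 (the same compound as 15) and 16. The forward key step condenses A2 with 16 and dehydrogenates the resulting 7,8-dihydropurine with FeCl3 or air, giving the di-Boc target A1 (the same compound as 19). In its favour: guanine enters last, the formyl position is unambiguous, and no cross-coupling with an insoluble 8-haloguanine is needed. On this point the alternative is the equal of the chosen plan, which adopts it unchanged as steps 11 and 12. Against it as the governing disconnection: it removes only the purine. It forms no bond of the 14-membered ring and sets no stereocentre, so the hard problem, access to A2, stays open. Structurally the two ideas are complementary. Mechanistically one is a polar condensation and oxidation at the periphery, the other an organometallic ring closure at the core. Step economy after the macrocycle is identical, so the total length is set entirely by how A2 is reached.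

Alternative 2: The cut is through two C-C bonds of the phenol ring (ring A in the lettering used here), which is assembled from a 2-pyrone and an alkyne. The precursor A4 is a cis-2,5-disubstituted N,N'-di-Cbz piperazine carrying a propargyl arm on C5 and a para-(pyron-5-yloxy)benzyl arm on C2. The forward key step heats A4 dilute at about 200 °C; intramolecular Diels-Alder addition and decarboxylative aromatisation would give the O-benzyl N,N'-di-Cbz macrocycle A3. A regiochemical correction is needed. If pyrone C3 bonded to the internal alkyne carbon, a 5-aryloxy group would end up para to the new benzylic carbon. A3 has it meta, so the consistent mapping is pyrone C6 to the internal and C3 to the terminal alkyne carbon, with the benzyloxy group on pyrone C4; A4 is drawn that way. In its favour: ring A and the macrocycle form together, and the strain is paid by an irreversible aromatisation without any metal. The piperazine is complete before closure, so no diketopiperazine has to form inside a strained ring; on that point it is better than the chosen plan. Against it: A4 needs a 4,5-dioxygenated 2-pyrone and a propargyl-bearing piperazine, both multistep. An electron-rich pyrone and an unactivated alkyne are poorly matched, hence the temperature, which the carbamates must survive. Only the tether decides between the meta-bridged and the para-bridged orientation. Both plans buy the two stereocentres from L-amino acids and set none in the key step (equal). In step economy the chosen plan is clearly shorter, and its precursor comes in four steps from commercial materials.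

Alternative 3: The cut is the C5-CH2 bond, the Cα-Cβ bond next to the one chosen here. The precursor A6 is the bis-lactim ether of a glycine/O-aryl-L-tyrosine diketopiperazine with a CH2Br group on ring A para to the methoxy group. The forward key step deprotonates the glycine-derived carbon with LDA at low temperature under dilution and lets it displace the benzylic bromide, giving the macrocyclic (2S,5S) bis-lactim ether A5. In its favour: an aza-enolate and a benzylic bromide react fast at -78 °C, and no palladium or stoichiometric silver is needed. On mildness and reagent cost it is better than the chosen plan. Against it: the step must create the C5 stereocentre, and the usual sense of bis-lactim alkylation is anti to the C2 substituent, which would be trans. Cis can only come from the reach of the tether. The C2-H of A6 is also acidic and is shielded by a benzyl group only, so the resident stereocentre is at risk. The bromide has to be unveiled next to acid-labile lactim ethers. After closure A5 still needs hydrolysis (which tends to open the ring to a bis-amino ester that must re-close) and reduction. Both plans close the same 14-membered ring at the same benzylic carbon (equal). The chosen plan sets no stereocentre and relies on a chelate-defined site, whereas this one rests on kinetic stereocontrol without a clear bias. Step counts would be similar or longer here.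

Key step: step 5

Remarks on the chemistry. Structures 7 and 8 were checked atom by atom against 20: iodide para to the methoxy group, ether oxygen meta to it, both α-carbons S, ring size 14. They are consistent and are kept unchanged. The design change concerns how 7 is reached: a tert-butyl ester cleaved by acid replaces a methyl ester cleaved by an organotin hydroxide, and peptide coupling before etherification removes two carbamate steps. Assumption: 16 is charged as its commercial sulfate and freed in the flask with NaOAc.

## Route

Step 1
Reactants: 1 4-borono-L-phenylalanine
Product: 2 tert-butyl 4-borono-L-phenylalaninate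
Conditions: Tf2NH (1.1 equiv), t-BuOAc, 0 °C to rt; aq. NaHCO3 work-up
Reagents that add atoms: tert-butyl acetate CC(=O)OC(C)(C)C
Why: Acid-promoted tert-butyl transfer from tert-butyl acetate is an established esterification of free amino acids, the ammonium form protecting nitrogen; an alkyl-substituted arylboronic acid should protodeboronate only slowly under anhydrous acid at room temperature, and the S centre is not involved.

Step 2
Reactants: 2 tert-butyl 4-borono-L-phenylalaninate; 3 N-phthaloyl-L-alanine
Product: 4 tert-butyl N-(N-phthaloyl-L-alanyl)-4-borono-L-phenylalaninate
Conditions: DIC, Oxyma, CH2Cl2/DMF, 0 °C to rt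
Reagents that add atoms: none
Why: Carbodiimide/Oxyma amide coupling; the phthalimido acid cannot form an oxazolone and no tertiary base is present, so the alanine centre should stay S, and the boronic acid is a spectator.

Step 3
Reactants: 4 tert-butyl N-(N-phthaloyl-L-alanyl)-4-borono-L-phenylalaninate (1.5 equiv); 5 5-iodo-2-methoxyphenol
Product: 6 tert-butyl N-(N-phthaloyl-L-alanyl)-O-(5-iodo-2-methoxyphenyl)-L-tyrosinate
Conditions: Cu(OAc)2 (1 equiv), pyridine (5 equiv), 4 Å MS, CH2Cl2, air, rt
Reagents that add atoms: none
Why: Chan-Lam O-arylation: the aryl group moves from boron to a phenoxide-bearing divalent copper, air raises it to trivalent copper and C-O reductive elimination follows at room temperature; an aryl iodide is inert under these conditions, a secondary amide N-H is arylated far more slowly than a phenol, and the α-centres are not epimerised; excess 4 offsets protodeboronation and oxidation of the boronic acid.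

Step 4
Reactants: 6 tert-butyl N-(N-phthaloyl-L-alanyl)-O-(5-iodo-2-methoxyphenyl)-L-tyrosinate
Product: 7 N-(N-phthaloyl-L-alanyl)-O-(5-iodo-2-methoxyphenyl)-L-tyrosine
Conditions: TFA/CH2Cl2 (1:3), H2O (2 %), 0 °C to rt
Reagents that add atoms: none
Why: Acidolysis of the tert-butyl ester (loss of isobutene) frees the acid without hydroxide, so phthalimide, C-I bond and both α-centres are untouched; the water intercepts the cation before it can alkylate ring A.

Step 5
Reactants: 7 N-(N-phthaloyl-L-alanyl)-O-(5-iodo-2-methoxyphenyl)-L-tyrosine
Product: 8 14-membered cyclophane dipeptide acid (N-phthaloyl; ring A O-methyl; alanine β-carbon bonded to ring A para to OMe; both α-carbons S)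
Conditions: Pd(OAc)2 (15 mol %), AgOAc (2.5 equiv), HFIP, 90 °C, 3 mM, sealed vessel
Reagents that add atoms: none
Why: The carboxylate and the deprotonated amide nitrogen of 7 bind divalent palladium as an N,O-chelate that holds the metal over the alanine methyl group, and acetate-assisted concerted metalation-deprotonation gives a five-membered palladacycle fused to the chelate ring. The aryl iodide, tethered through the tyrosine side chain, adds oxidatively to give tetravalent palladium, C(sp3)-C(sp2) reductive elimination forms the ring A-CH2 bond, and AgOAc removes iodide as AgI and returns Pd(OAc)2. The closest known reaction type is the peptide-directed β-C(sp3)-H arylation of N-terminal N-phthaloyl alanine with aryl iodides, including its intramolecular use to tie side-chain aryl iodides into cyclophane peptides. Mode of closure: the 14-membered ring arises by contraction of a 15-membered palladacycle in which both termini sit on the same metal, so the strain is met in an organometallic intermediate and not in a bimolecular transition state. No stereocentre is formed; both α-carbons are spectators, since the phthalimide has no N-H and offers no path to an oxazolone. The step needs the alanine methyl to react in preference to the tyrosine CH2 and the arene C-H bonds, which the 5,5-fused chelate geometry secures because only the N-terminal β-carbon can reach the metal. It also needs ring closure to beat intermolecular coupling, secured by the 3 mM concentration, and a single arylation, secured because the only aryl iodide is consumed in the closure.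

Step 6
Reactants: 8 14-membered cyclophane dipeptide acid (N-phthaloyl)
Product: 9 macrocyclic amino acid (free NH2 on the alanine-derived carbon; free CO2H; ring A O-methyl)
Conditions: N2H4·H2O (4 equiv), EtOH, 50 °C; then dilute HCl, filtration
Reagents that add atoms: none
Why: Hydrazinolysis of the phthalimide (Gabriel-type deprotection): two acyl substitutions release the primary amine and insoluble phthalhydrazide; the carboxylate and the secondary amide are inert to hydrazine at this temperature and nothing basic enough to epimerise is present.

Step 7
Reactants: 9 macrocyclic amino acid
Product: 11 macrocyclic (3S,6S)-diketopiperazine (ring A O-methyl), via amino methyl ester hydrochloride 10 (not isolated)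
Conditions: SOCl2, MeOH, 0 to 40 °C; evaporate; then NMM (1.1 equiv), AcOH (0.1 M), 2-butanol/toluene, reflux, 3 mM
Reagents that add atoms: none
Why: Fischer esterification under HCl creates no activated acyl species, hence no oxazolone at the C-terminal tyrosine; intramolecular aminolysis of the methyl ester (6-exo-trig) is the classical diketopiperazine closure, N-methylated cyclophane dipeptides of this ring size are known with a cis amide at this position, and dilution should suppress the cyclodimer.

Step 8
Reactants: 11 macrocyclic (3S,6S)-diketopiperazine
Product: 12 macrocyclic (2S,5S)-piperazine, ring A O-methyl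
Conditions: BH3·THF (10 equiv), THF, reflux; then MeOH, 6 M HCl, reflux; NaOH work-up
Reagents that add atoms: none
Why: Borane reduction of secondary lactams to amines; the hydride source is electrophilic and non-basic, so the centres that become C2 and C5 should not epimerise, acidic methanolysis breaks the amine-borane adducts, and aryl ethers are inert.

Step 9
Reactants: 12 macrocyclic (2S,5S)-piperazine, ring A O-methyl
Product: 13 macrocyclic (2S,5S)-piperazine phenol (purine-free core of the target)
Conditions: BBr3 (6 equiv), CH2Cl2, -78 °C to rt; MeOH quench; aq. NaHCO3
Reagents that add atoms: none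
Why: Lewis-acid ether cleavage: BBr3 binds the methoxy oxygen and bromide attacks the methyl carbon (SN2); the diaryl ether offers no sp3 carbon and survives, and the amines are only held as adducts that methanol releases.

Step 10
Reactants: 13 macrocyclic (2S,5S)-piperazine phenol
Product: 14 N,N'-di-Boc macrocyclic piperazine phenol
Conditions: Boc2O (2.3 equiv), Et3N, MeOH, 0 °C to rt
Reagents that add atoms: di-tert-butyl dicarbonate CC(C)(C)OC(=O)OC(=O)OC(C)(C)C
Why: Carbamoylation of the two secondary amines; in methanol any aryl carbonate at the phenol is solvolysed, so only nitrogen stays protected, which shields the amines from formaldehyde and from the aldehyde of 15.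

Step 11
Reactants: 14 N,N'-di-Boc macrocyclic piperazine phenol
Product: 15 N,N'-di-Boc macrocyclic salicylaldehyde (CHO on ring A ortho to OH)
Conditions: MgCl2 (3 equiv), Et3N (6 equiv), (CH2O)n (10 equiv), MeCN, reflux; cold 1 M HCl work-up
Reagents that add atoms: formaldehyde (as paraformaldehyde) C=O
Why: Magnesium-mediated ortho-formylation of phenols (Casnati-Skattebøl): the magnesium phenoxide delivers formaldehyde to the ortho carbon through a six-membered chelate and a second formaldehyde takes a hydride from the benzylic alkoxide; para is blocked by CH2 and one ortho position by the aryloxy group, so only the required carbon can react, and ring B has no phenol.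

Step 12
Reactants: 15 N,N'-di-Boc macrocyclic salicylaldehyde; 16 2,5,6-triaminopyrimidin-4(3H)-one
Product: 19 N,N'-di-Boc-guanipiperazine A, via Schiff base 17 (not isolated), via 7,8-dihydropurine 18 (not isolated)
Conditions: 16·H2SO4 (1.2 equiv), NaOAc, DMSO, 80 °C; then FeCl3 (10 mol %), air, 100 °C
Reagents that add atoms: none
Why: Traube-type purine synthesis from an aldehyde: the 5-amino group, the only one not tied up as an amidine, forms Schiff base 17, the 6-amino group adds to it to give aminal 18, and iron-catalysed aerobic dehydrogenation aromatises the imidazole, the standard route to 8-arylguanines; air as terminal oxidant is mild toward the phenol, and the transient centre at C8 of 18 is erased.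

Step 13
Reactants: 19 N,N'-di-Boc-guanipiperazine A
Product: 20 guanipiperazine A
Conditions: TFA/CH2Cl2 (1:4), 0 °C to rt; then NH3 in MeOH
Reagents that add atoms: none
Why: Acidolysis of both tert-butyl carbamates (loss of isobutene and CO2); guanine, phenol, diaryl ether and the non-epimerisable C2 and C5 centres are stable to TFA, and neutralisation gives the free base.

## Compound list

1 | 4-borono-L-phenylalanine | N[C@@H](Cc1ccc(B(O)O)cc1)C(=O)O | starting material
2 | tert-butyl 4-borono-L-phenylalaninate | N[C@@H](Cc1ccc(B(O)O)cc1)C(=O)OC(C)(C)C | intermediate
3 | N-phthaloyl-L-alanine | C[C@H](N1C(=O)c2ccccc2C1=O)C(=O)O | starting material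
4 | tert-butyl N-(N-phthaloyl-L-alanyl)-4-borono-L-phenylalaninate | C[C@H](N1C(=O)c2ccccc2C1=O)C(=O)N[C@@H](Cc1ccc(B(O)O)cc1)C(=O)OC(C)(C)C | intermediate
5 | 5-iodo-2-methoxyphenol | COc1ccc(I)cc1O | starting material
6 | tert-butyl N-(N-phthaloyl-L-alanyl)-O-(5-iodo-2-methoxyphenyl)-L-tyrosinate | COc1ccc(I)cc1Oc1ccc(cc1)C[C@@H](C(=O)OC(C)(C)C)NC(=O)[C@H](C)N1C(=O)c2ccccc2C1=O | intermediate
7 | N-(N-phthaloyl-L-alanyl)-O-(5-iodo-2-methoxyphenyl)-L-tyrosine | COc1ccc(I)cc1Oc1ccc(cc1)C[C@@H](C(=O)O)NC(=O)[C@H](C)N1C(=O)c2ccccc2C1=O | intermediate
8 | 14-membered cyclophane dipeptide acid, N-phthaloyl, ring A O-methyl, (S,S) | COc1ccc2cc1Oc1ccc(cc1)C[C@@H](C(=O)O)NC(=O)[C@@H](N1C(=O)c3ccccc3C1=O)C2 | intermediate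
9 | macrocyclic amino acid, (S,S) | COc1ccc2cc1Oc1ccc(cc1)C[C@@H](C(=O)O)NC(=O)[C@@H](N)C2 | intermediate
10 | macrocyclic amino methyl ester hydrochloride, (S,S) | COc1ccc2cc1Oc1ccc(cc1)C[C@@H](C(=O)OC)NC(=O)[C@@H](N)C2.Cl | intermediate
11 | macrocyclic (3S,6S)-diketopiperazine, ring A O-methyl | COc1ccc2cc1Oc1ccc(cc1)C[C@H]1C(=O)N[C@@H](C2)C(=O)N1 | intermediate
12 | macrocyclic (2S,5S)-piperazine, ring A O-methyl | COc1ccc2cc1Oc1ccc(cc1)C[C@H]1CN[C@H](CN1)C2 | intermediate
13 | macrocyclic (2S,5S)-piperazine phenol | Oc1ccc2cc1Oc1ccc(cc1)C[C@H]1CN[C@H](CN1)C2 | intermediate
14 | N,N'-di-Boc macrocyclic piperazine phenol | Oc1ccc2cc1Oc1ccc(cc1)C[C@H]1CN(C(=O)OC(C)(C)C)[C@H](CN1C(=O)OC(C)(C)C)C2 | intermediate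
15 | N,N'-di-Boc macrocyclic salicylaldehyde | O=Cc1cc2cc(c1O)Oc1ccc(cc1)C[C@H]1CN(C(=O)OC(C)(C)C)[C@H](CN1C(=O)OC(C)(C)C)C2 | intermediate
16 | 2,5,6-triaminopyrimidin-4(3H)-one | Nc1nc(N)c(N)c(=O)[nH]1 | starting material
17 | Schiff base of 15 at the 5-amino group of 16 | Nc1nc(N)c(/N=C/c2cc3cc(c2O)Oc2ccc(cc2)C[C@H]2CN(C(=O)OC(C)(C)C)[C@H](CN2C(=O)OC(C)(C)C)C3)c(=O)[nH]1 | intermediate
18 | 8-aryl-7,8-dihydroguanine (aminal, C8 unassigned) | Nc1nc2NC(c3cc4cc(c3O)Oc3ccc(cc3)C[C@H]3CN(C(=O)OC(C)(C)C)[C@H](CN3C(=O)OC(C)(C)C)C4)Nc2c(=O)[nH]1 | intermediate
19 | N,N'-di-Boc-guanipiperazine A | Nc1nc2nc(-c3cc4cc(c3O)Oc3ccc(cc3)C[C@H]3CN(C(=O)OC(C)(C)C)[C@H](CN3C(=O)OC(C)(C)C)C4)[nH]c2c(=O)[nH]1 | intermediate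
20 | guanipiperazine A | Nc1nc2nc(-c3cc4cc(c3O)Oc3ccc(cc3)C[C@H]3CN[C@H](CN3)C4)[nH]c2c(=O)[nH]1 | target

## Step count and least certain steps

Total: 13 steps. Longest linear sequence: 13 steps (1 to 20); 3, 5 and 16 are commercial and enter directly.

Step 5 (key step). The most likely failure is intermolecular arylation giving oligomers, together with hydrodeiodination, because the tethered iodide must reach the palladacycle across a strained 15-membered arrangement. Any zerovalent palladium formed at 90 °C would also consume iodide by homocoupling. The fallback closes the same ring at the diaryl ether instead; it sets out from 2 and returns at 8. Commercial 3-hydroxy-4-methoxy-L-phenylalanine F1 would be phthaloylated (N-carbethoxyphthalimide, Na2CO3, water) to N-phthaloyl-3-hydroxy-4-methoxy-L-phenylalanine F2 and coupled with 2 (DIC, Oxyma) to tert-butyl N-(N-phthaloyl-3-hydroxy-4-methoxy-L-phenylalanyl)-4-borono-L-phenylalaninate F3. An intramolecular Chan-Lam coupling (Cu(OAc)2, pyridine, 4 Å MS, O2, CH2Cl2, high dilution) would give the macrocyclic N-phthaloyl dipeptide tert-butyl ester F4, and TFA would then give 8.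

Step 7. The six-membered ring may fail to close because the amide inside the 14-membered ring has to rotate to cis. Intermolecular aminolysis (cyclodimer, oligomer) and slow epimerisation at the ester α-carbon could then take over. The fallback forms the piperazine without any cis-amide intermediate; it sets out from 9 and returns at 12. BH3·THF would reduce both the acid and the amide of 9 to the macrocyclic diamino alcohol F5. Both nitrogens would be sulfonylated with 2-nitrobenzenesulfonyl chloride/Et3N to the bis(2-nitrobenzenesulfonamide) F6. An intramolecular Fukuyama-Mitsunobu reaction (PPh3, DIAD, THF) of the primary sulfonamide N-H with the primary alcohol would close the N,N'-bis(2-nitrobenzenesulfonyl)piperazine F7, and PhSH/K2CO3 in DMF would free 12.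

Step 12. Condensation may stay incomplete because 16 is poorly soluble, and the electron-rich phenol ring may be oxidised (oxidative coupling) under iron and air. Partial thermal loss of Boc would be harmless. The fallback is the non-oxidative acylation and cyclodehydration form of the Traube synthesis; it sets out from 15 and returns at 19. Pinnick oxidation (NaClO2, NaH2PO4, 2-methyl-2-butene, t-BuOH/H2O) would give the N,N'-di-Boc macrocyclic salicylic acid F8. EDC/HOBt coupling with 16 at its 5-amino group in DMF would give the 5-aroylamino-2,6-diaminopyrimidin-4(3H)-one F9, and aqueous NaOH/EtOH at reflux would close the imidazole to 19.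

Step 1. Protodeboronation or incomplete esterification may occur, and the amphoteric amino boronic ester may be lost to the aqueous phase on work-up. The fallback uses a methyl ester and a non-basic ester cleavage; it sets out from 1 and returns at 7. SOCl2/MeOH would give methyl 4-borono-L-phenylalaninate hydrochloride F10. Coupling with 3 (DIC, Oxyma, NMM) would give methyl N-(N-phthaloyl-L-alanyl)-4-borono-L-phenylalaninate F11, and Chan-Lam coupling with 5 as in step 3 would give methyl N-(N-phthaloyl-L-alanyl)-O-(5-iodo-2-methoxyphenyl)-L-tyrosinate F12. Me3SnOH in 1,2-dichloroethane at 70 °C, followed by dilute HCl work-up, would cleave the ester to 7 without opening the phthalimide.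

## Further compounds

F1 | step 5 | 3-hydroxy-4-methoxy-L-phenylalanine | N[C@@H](Cc1ccc(OC)c(O)c1)C(=O)O
F2 | step 5 | N-phthaloyl-3-hydroxy-4-methoxy-L-phenylalanine | O=C(O)[C@H](Cc1ccc(OC)c(O)c1)N1C(=O)c2ccccc2C1=O
F3 | step 5 | tert-butyl N-(N-phthaloyl-3-hydroxy-4-methoxy-L-phenylalanyl)-4-borono-L-phenylalaninate | COc1ccc(C[C@H](N2C(=O)c3ccccc3C2=O)C(=O)N[C@@H](Cc2ccc(B(O)O)cc2)C(=O)OC(C)(C)C)cc1O
F4 | step 5 | macrocyclic N-phthaloyl dipeptide tert-butyl ester | COc1ccc2cc1Oc1ccc(cc1)C[C@@H](C(=O)OC(C)(C)C)NC(=O)[C@@H](N1C(=O)c3ccccc3C1=O)C2
F5 | step 7 | macrocyclic diamino alcohol | COc1ccc2cc1Oc1ccc(cc1)C[C@@H](CO)NC[C@@H](N)C2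
F6 | step 7 | macrocyclic bis(2-nitrobenzenesulfonamide) alcohol | COc1ccc2cc1Oc1ccc(cc1)C[C@@H](CO)N(S(=O)(=O)c1ccccc1[N+](=O)[O-])C[C@@H](NS(=O)(=O)c1ccccc1[N+](=O)[O-])C2
F7 | step 7 | N,N'-bis(2-nitrobenzenesulfonyl) macrocyclic piperazine, ring A O-methyl | COc1ccc2cc1Oc1ccc(cc1)C[C@H]1CN(S(=O)(=O)c3ccccc3[N+](=O)[O-])[C@H](CN1S(=O)(=O)c1ccccc1[N+](=O)[O-])C2
F8 | step 12 | N,N'-di-Boc macrocyclic salicylic acid | OC(=O)c1cc2cc(c1O)Oc1ccc(cc1)C[C@H]1CN(C(=O)OC(C)(C)C)[C@H](CN1C(=O)OC(C)(C)C)C2
F9 | step 12 | 5-aroylamino-2,6-diaminopyrimidin-4(3H)-one amide | Nc1nc(N)c(NC(=O)c2cc3cc(c2O)Oc2ccc(cc2)C[C@H]2CN(C(=O)OC(C)(C)C)[C@H](CN2C(=O)OC(C)(C)C)C3)c(=O)[nH]1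
F10 | step 1 | methyl 4-borono-L-phenylalaninate hydrochloride | N[C@@H](Cc1ccc(B(O)O)cc1)C(=O)OC.Cl
F11 | step 1 | methyl N-(N-phthaloyl-L-alanyl)-4-borono-L-phenylalaninate | C[C@H](N1C(=O)c2ccccc2C1=O)C(=O)N[C@@H](Cc1ccc(B(O)O)cc1)C(=O)OC
F12 | step 1 | methyl N-(N-phthaloyl-L-alanyl)-O-(5-iodo-2-methoxyphenyl)-L-tyrosinate | COc1ccc(I)cc1Oc1ccc(cc1)C[C@@H](C(=O)OC)NC(=O)[C@H](C)N1C(=O)c2ccccc2C1=O
A1 | alternative 1 | N,N'-di-Boc-guanipiperazine A (same compound as 19) | Nc1nc2nc(-c3cc4cc(c3O)Oc3ccc(cc3)C[C@H]3CN(C(=O)OC(C)(C)C)[C@H](CN3C(=O)OC(C)(C)C)C4)[nH]c2c(=O)[nH]1
A2 | alternative 1 | N,N'-di-Boc macrocyclic salicylaldehyde (same compound as 15) | O=Cc1cc2cc(c1O)Oc1ccc(cc1)C[C@H]1CN(C(=O)OC(C)(C)C)[C@H](CN1C(=O)OC(C)(C)C)C2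
A3 | alternative 2 | O-benzyl N,N'-di-Cbz macrocyclic piperazine | c1ccc(cc1)COc1ccc2cc1Oc1ccc(cc1)C[C@H]1CN(C(=O)OCc3ccccc3)[C@H](CN1C(=O)OCc1ccccc1)C2
A4 | alternative 2 | 4-benzyloxy-5-aryloxy-2-pyrone tethered to a (2S,5S)-N,N'-di-Cbz-5-propargylpiperazine | O=c1cc(OCc2ccccc2)c(Oc2ccc(cc2)C[C@H]2CN(C(=O)OCc3ccccc3)[C@H](CN2C(=O)OCc2ccccc2)CC#C)co1
A5 | alternative 3 | macrocyclic (2S,5S) bis-lactim ether, ring A O-methyl | COc1ccc2cc1Oc1ccc(cc1)C[C@H]1C(OC)=N[C@H](C(OC)=N1)C2
A6 | alternative 3 | (2S)-bis-lactim ether with ring A benzylic bromide | COc1ccc(CBr)cc1Oc1ccc(cc1)C[C@H]1C(OC)=NCC(OC)=N1
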